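Retrosynthesis: the C3–O ester bond is cut first, then N1–C2 of ring A (imine reduction), then N1–C8a and C3–O together through a temporary N–O bond (acylnitroso Diels–Alder reaction), then C4a–C4 (Suzuki coupling) and C5=C1' (aldol condensation on cyclohexanone).
Forward: ring B is bought as cyclohexanone; the C8 chain is joined at C5=C1' and the butenyl arm at C4a–C4; the cycloaddition closes a 3,6-dihydro-1,2-oxazine that is not a ring of the target and is reopened at N–O; ring A then closes at N1–C2, the C4=C4a–C5=C1' diene is saturated and the dienoate is attached last.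
Enabling feature: N1 on C8a and the oxygen on C3 are 1,4-related through C4a and C4 of ring A and lie syn, the imprint of an N=O dienophile on a C8a=C4a–C4=C3 diene; O3, H4a and H5 sit on one face of rings A and B, so the C3 hydroxyl can guide the later reductions.
Stereochemistry: C5' comes from (R)-2-propyloxirane; C8a and C3 from the suprafacial cycloaddition, its face chosen by a C2 silyloxy centre from (S)-but-3-yn-2-ol that is later oxidised away; C2 from hydride delivery to the cyclic imine on the O3 face; C4a and C5 from hydroxyl-directed hydrogenation.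

Key step: step 10

Remark: all intermediates carry the atom labels of the target (N1, C2–C8a of the decahydroquinoline; C1'–C8' of the side chain).
Remark: keto carbamate 22 is drawn open-chain; it may equilibrate with its cyclic N-Boc hemiaminal, which changes nothing in step 14.

Step 1
Reactants: 1 (R)-2-propyloxirane; 2 but-3-en-1-ylmagnesium bromide (THF solution)
Product: 3 (4R)-non-8-en-4-ol
Conditions: CuI (10 mol%), THF, −40 to 0 °C; then 1 M HCl
Reagents that add atoms: none
Why: Copper-catalysed Grignard opening of a terminal epoxide is an SN2 reaction at the unsubstituted carbon, so the carbinol centre (the future C5') keeps the R configuration of the oxirane.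

Step 2
Reactants: 3 (4R)-non-8-en-4-ol
Product: 4 tert-butyl[(4R)-non-8-en-4-yloxy]diphenylsilane
Conditions: t-BuPh2SiCl, imidazole, DMF, 23 °C
Reagents that add atoms: tert-butyl(chloro)diphenylsilane, CC(C)(C)[Si](Cl)(c1ccccc1)c1ccccc1
Why: Silylation of a secondary alcohol with a silyl chloride and imidazole is routine, and the tert-butyldiphenylsilyl ether is chosen because it should survive the acids of steps 11 and 14 and fall only to fluoride.

Step 3
Reactants: 4 tert-butyl[(4R)-non-8-en-4-yloxy]diphenylsilane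
Product: 5 (5R)-5-(tert-butyldiphenylsilyloxy)octanal
Conditions: O3, CH2Cl2, −78 °C; then PPh3, −78 to 23 °C
Reagents that add atoms: ozone, [O-][O+]=O
Why: Ozonolysis with reductive work-up cleaves the terminal alkene to the aldehyde and leaves the silyl ether and the stereocentre untouched.

Step 4
Reactants: 6 cyclohexanone; 5 (5R)-5-(tert-butyldiphenylsilyloxy)octanal
Product: 8 2-[(5R)-5-(tert-butyldiphenylsilyloxy)-1-hydroxyoctyl]cyclohexan-1-one (diastereomer mixture at C1' and the ring carbon), via cyclohexanone lithium enolate 7 (not isolated)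
Conditions: LiN(iPr)2, THF, −78 °C; then 5, −78 °C; then AcOH
Reagents that add atoms: none
Why: Directed aldol addition of a preformed lithium enolate to an aldehyde at −78 °C outruns enolisation of the aldehyde, and the two new centres need no control because both are destroyed in step 5.

Step 5
Reactants: 8 2-[(5R)-5-(tert-butyldiphenylsilyloxy)-1-hydroxyoctyl]cyclohexan-1-one
Product: 10 (2E)-2-[(5R)-5-(tert-butyldiphenylsilyloxy)octylidene]cyclohexan-1-one, via aldol mesylate 9 (not isolated)
Conditions: MsCl, Et3N, CH2Cl2, 0 °C; then DBU, 23 °C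
Reagents that add atoms: none
Why: Mesylation followed by base-induced elimination (E1cB) should give the conjugated enone as the E isomer, because the chain turns away from the carbonyl group; this fixes the C5=C1' geometry.

Step 6
Reactants: 10 (2E)-2-[(5R)-5-(tert-butyldiphenylsilyloxy)octylidene]cyclohexan-1-one
Product: 12 (6E)-6-[(5R)-5-(tert-butyldiphenylsilyloxy)octylidene]cyclohex-1-en-1-yl trifluoromethanesulfonate, via lithium dienolate 11 (not isolated)
Conditions: LiN(iPr)2, THF, −78 °C; then PhNTf2, −78 to 0 °C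
Reagents that add atoms: N-phenylbis(trifluoromethanesulfonimide), O=S(=O)(N(c1ccccc1)S(=O)(=O)C(F)(F)F)C(F)(F)F
Why: Kinetic deprotonation of an α,β-unsaturated ketone by a hindered lithium amide takes the α′ proton, and O-sulfonylation of the cross-conjugated enolate (enol triflate formation) places the C8a=C4a double bond and the leaving group on C4a.

Step 7
Reactants: 13 (S)-but-3-yn-2-ol
Product: 14 (S)-triethyl(but-3-yn-2-yloxy)silane
Conditions: Et3SiCl, imidazole, CH2Cl2, 0 °C
Reagents that add atoms: chlorotriethylsilane, CC[Si](Cl)(CC)CC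
Why: Routine silylation gives a triethylsilyl ether that can later be removed beside the tert-butyldiphenylsilyl ether and that serves as the bulky face-directing group of step 10.

Step 8
Reactants: 14 (S)-triethyl(but-3-yn-2-yloxy)silane
Product: 15 triethyl{[(2S,3E)-4-(4,4,5,5-tetramethyl-1,3,2-dioxaborolan-2-yl)but-3-en-2-yl]oxy}silane
Conditions: pinacolborane, Cp2Zr(H)Cl (5 mol%), Et3N (10 mol%), neat, 60 °C
Reagents that add atoms: pinacolborane, CC1(C)OBOC1(C)C
Why: Zirconocene hydride-catalysed hydroboration of a terminal alkyne with pinacolborane is a syn, anti-Markovnikov addition and should give the E alkenylboronate only.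

Step 9
Reactants: 12 (6E)-6-[(5R)-5-(tert-butyldiphenylsilyloxy)octylidene]cyclohex-1-en-1-yl trifluoromethanesulfonate; 15 triethyl{[(2S,3E)-4-(4,4,5,5-tetramethyl-1,3,2-dioxaborolan-2-yl)but-3-en-2-yl]oxy}silane
Product: 16 (6E)-6-[(5R)-5-(tert-butyldiphenylsilyloxy)octylidene]-1-[(1E,3S)-3-(triethylsilyloxy)but-1-en-1-yl]cyclohex-1-ene
Conditions: Pd(PPh3)4 (5 mol%), K3PO4 (3 M aq.), 1,4-dioxane, 50 °C
Reagents that add atoms: none
Why: Suzuki–Miyaura coupling of an enol triflate with an alkenylboronate (oxidative addition to zerovalent palladium, transmetalation, reductive elimination) retains both alkene geometries and forms the C4a–C4 bond of the cross-conjugated triene.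

Step 10
Reactants: 16 (6E)-6-[(5R)-5-(tert-butyldiphenylsilyloxy)octylidene]-1-[(1E,3S)-3-(triethylsilyloxy)but-1-en-1-yl]cyclohex-1-ene; 17 tert-butyl N-hydroxycarbamate
Product: 19 tert-butyl (3R,8aR,5E)-5-[(5R)-5-(tert-butyldiphenylsilyloxy)octylidene]-3-[(1S)-1-(triethylsilyloxy)ethyl]-3,5,6,7,8,8a-hexahydro-1H-2,1-benzoxazine-1-carboxylate, via tert-butyl nitrosoformate 18 (not isolated)
Conditions: Bu4NIO4 (1.05 equiv), CH2Cl2, 0 °C; 17 (1.0 equiv) added over 2 h to 16 (1.1 equiv)
Reagents that add atoms: none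
Why: Periodate oxidises 17 to the nitrosoformate 18, whose N=O bond is the 2π partner of a concerted, asynchronous, suprafacial [4+2] cycloaddition (acylnitroso hetero-Diels–Alder reaction, well known for acyclic 1,3-dienes) across C8a=C4a–C4=C3, the only diene of 16 that can become s-cis because C8a=C4a and C5=C1' are held transoid by ring B. The 3,6-dihydro-1,2-oxazine ring is closed by this intermolecular cycloaddition itself, N–C8a and O–C3 forming in one event. C8a and C3 are created together and their cis relationship follows from suprafacial addition to the E-configured C3=C4 and the ring-fixed C8a=C4a termini; the face, and hence 3R,8aR, should be chosen by the 2S silyloxy centre, whose C2–H eclipses C3=C4 (least allylic 1,3-strain) so that the dienophile enters anti to the bulky OSiEt3 group, the same face that an in-plane alkoxy arrangement with methyl anti would select. Regioselectivity (N to C8a) should come from the larger HOMO coefficient at C8a, the terminus next to the doubly substituted C4a, and from the branched C3 terminus repelling the N-Boc end. Mono-addition is also needed, because 19 contains a new s-cis 1,2-bis(alkylidene)cyclohexane diene; slow addition of 17 to a slight excess of 16 and the deactivation of that diene by its allylic N and O substituents should hold the reaction at 19.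

Step 11
Reactants: 19 tert-butyl (3R,8aR,5E)-5-[(5R)-5-(tert-butyldiphenylsilyloxy)octylidene]-3-[(1S)-1-(triethylsilyloxy)ethyl]-3,5,6,7,8,8a-hexahydro-1H-2,1-benzoxazine-1-carboxylate
Product: 20 tert-butyl (3R,8aR,5E)-5-[(5R)-5-(tert-butyldiphenylsilyloxy)octylidene]-3-[(1S)-1-hydroxyethyl]-3,5,6,7,8,8a-hexahydro-1H-2,1-benzoxazine-1-carboxylate
Conditions: pyridinium p-toluenesulfonate (cat.), MeOH–CH2Cl2, 0 °C
Reagents that add atoms: none
Why: Mild acid methanolysis (selective desilylation) removes a triethylsilyl ether far faster than a tert-butyldiphenylsilyl ether and touches neither the carbamate nor the N–O bond.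

Step 12
Reactants: 20 tert-butyl (3R,8aR,5E)-5-[(5R)-5-(tert-butyldiphenylsilyloxy)octylidene]-3-[(1S)-1-hydroxyethyl]-3,5,6,7,8,8a-hexahydro-1H-2,1-benzoxazine-1-carboxylate
Product: 21 tert-butyl (3R,8aR,5E)-3-acetyl-5-[(5R)-5-(tert-butyldiphenylsilyloxy)octylidene]-3,5,6,7,8,8a-hexahydro-1H-2,1-benzoxazine-1-carboxylate
Conditions: Dess–Martin periodinane, NaHCO3, CH2Cl2, 0 °C
Reagents that add atoms: none
Why: Dess–Martin oxidation under buffered conditions free of soluble base should give the C2 methyl ketone without epimerising the acidic C3–H or provoking base-induced N–O fragmentation.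

Step 13
Reactants: 21 tert-butyl (3R,8aR,5E)-3-acetyl-5-[(5R)-5-(tert-butyldiphenylsilyloxy)octylidene]-3,5,6,7,8,8a-hexahydro-1H-2,1-benzoxazine-1-carboxylate
Product: 22 tert-butyl N-[(1R,2Z,3E)-3-[(5R)-5-(tert-butyldiphenylsilyloxy)octylidene]-2-[(2R)-2-hydroxy-3-oxobutylidene]cyclohexyl]carbamate
Conditions: Mo(CO)6, MeCN–H2O (15:1), 80 °C
Reagents that add atoms: none
Why: Reductive N–O cleavage of N-acyl dihydro-oxazines by zerovalent molybdenum in wet acetonitrile leaves ketone, alkenes, carbamate and the C3 and C8a configurations intact and releases the cis-1,4 amino alcohol as a Z allylic alcohol.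

Step 14
Reactants: 22 tert-butyl N-[(1R,2Z,3E)-3-[(5R)-5-(tert-butyldiphenylsilyloxy)octylidene]-2-[(2R)-2-hydroxy-3-oxobutylidene]cyclohexyl]carbamate
Product: 25 (2S,3R,8aR,5E)-5-[(5R)-5-(tert-butyldiphenylsilyloxy)octylidene]-2-methyl-1,2,3,5,6,7,8,8a-octahydroquinolin-3-ol, via free amino ketone 23 (not isolated), via cyclic imine 24 (not isolated)
Conditions: TFA–CH2Cl2 (1:4), 0 °C; evaporate cold; then NaBH(OAc)3, ClCH2CH2Cl, −20 to 0 °C; aq. NaHCO3
Reagents that add atoms: none
Why: Acidolysis of Boc frees the amine, which condenses with the C2 ketone to a six-membered imine (ring A closed at N1–C2, intramolecular reductive amination), and the C3 hydroxyl, exchanged onto the acetoxyborohydride, should deliver hydride to C2 on its own face, which is also the axial trajectory leaving methyl, hydroxyl and C8 equatorial, so C2 becomes S.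

Step 15
Reactants: 25 (2S,3R,8aR,5E)-5-[(5R)-5-(tert-butyldiphenylsilyloxy)octylidene]-2-methyl-1,2,3,5,6,7,8,8a-octahydroquinolin-3-ol
Product: 26 tert-butyl (2S,3R,8aR,5E)-5-[(5R)-5-(tert-butyldiphenylsilyloxy)octylidene]-3-hydroxy-2-methyl-3,5,6,7,8,8a-hexahydroquinoline-1(2H)-carboxylate
Conditions: Boc2O, Et3N, MeOH, 45 °C
Reagents that add atoms: di-tert-butyl dicarbonate, CC(C)(C)OC(=O)OC(=O)OC(C)(C)C
Why: Carbamate formation with Boc2O without an acylation catalyst is selective for nitrogen over the secondary alcohol, and nitrogen must be masked because a basic amine would deactivate the iridium catalyst of step 16 and be acylated in step 17.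

Step 16
Reactants: 26 tert-butyl (2S,3R,8aR,5E)-5-[(5R)-5-(tert-butyldiphenylsilyloxy)octylidene]-3-hydroxy-2-methyl-3,5,6,7,8,8a-hexahydroquinoline-1(2H)-carboxylate
Product: 27 tert-butyl (2S,3R,4aS,5S,8aR)-5-[(5R)-5-(tert-butyldiphenylsilyloxy)octyl]-3-hydroxy-2-methyloctahydroquinoline-1(2H)-carboxylate
Conditions: [Ir(cod)(PCy3)(py)]PF6 (10 mol%), H2 (1–5 bar), CH2Cl2, 23 °C
Reagents that add atoms: none
Why: In this hydroxyl-directed homogeneous hydrogenation the C3 hydroxyl binds the cationic iridium centre, so hydrogen should add to the C4=C4a–C5=C1' diene from the hydroxyl face, which is also the open face of the emerging cis-fused bicycle, placing H4a and H5 cis to O3 (4aS,5S).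

Step 17
Reactants: 27 tert-butyl (2S,3R,4aS,5S,8aR)-5-[(5R)-5-(tert-butyldiphenylsilyloxy)octyl]-3-hydroxy-2-methyloctahydroquinoline-1(2H)-carboxylate; 28 (2E,4E)-octa-2,4-dienoic acid
Product: 30 tert-butyl (2S,3R,4aS,5S,8aR)-5-[(5R)-5-(tert-butyldiphenylsilyloxy)octyl]-2-methyl-3-[(2E,4E)-octa-2,4-dienoyloxy]octahydroquinoline-1(2H)-carboxylate, via mixed anhydride 29 (not isolated)
Conditions: 2,4,6-Cl3C6H2COCl, Et3N, THF, 23 °C; then 27, 4-(dimethylamino)pyridine, toluene, 23 to 40 °C
Reagents that add atoms: none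
Why: Yamaguchi esterification through the mixed anhydride acylates hindered secondary alcohols under mild conditions that should preserve the E,E geometry of the dienoate.

Step 18
Reactants: 30 tert-butyl (2S,3R,4aS,5S,8aR)-5-[(5R)-5-(tert-butyldiphenylsilyloxy)octyl]-2-methyl-3-[(2E,4E)-octa-2,4-dienoyloxy]octahydroquinoline-1(2H)-carboxylate
Product: 31 tert-butyl (2S,3R,4aS,5S,8aR)-5-[(5R)-5-hydroxyoctyl]-2-methyl-3-[(2E,4E)-octa-2,4-dienoyloxy]octahydroquinoline-1(2H)-carboxylate
Conditions: HF·pyridine, pyridine, THF, 0 to 23 °C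
Reagents that add atoms: none
Why: Fluoride-mediated desilylation cleaves the tert-butyldiphenylsilyl ether, while carbamate and dienoate ester are inert to buffered HF·pyridine.

Step 19
Reactants: 31 tert-butyl (2S,3R,4aS,5S,8aR)-5-[(5R)-5-hydroxyoctyl]-2-methyl-3-[(2E,4E)-octa-2,4-dienoyloxy]octahydroquinoline-1(2H)-carboxylate
Product: 32 lepadin H, (2S,3R,4aS,5S,8aR)-5-[(5R)-5-hydroxyoctyl]-2-methyldecahydroquinolin-3-yl (2E,4E)-octa-2,4-dienoate
Conditions: TFA, CH2Cl2, 0 °C; then aq. NaHCO3
Reagents that add atoms: none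
Why: Acidolytic carbamate cleavage (loss of isobutene and CO2) frees the secondary amine, and the dienoate ester and the C5' alcohol should be stable to cold TFA.

Compound list
1 | (R)-2-propyloxirane | CCC[C@@H]1CO1 | starting material
2 | but-3-en-1-ylmagnesium bromide | C=CCC[Mg]Br | starting material
3 | (4R)-non-8-en-4-ol | CCC[C@@H](O)CCCC=C | intermediate
4 | tert-butyl[(4R)-non-8-en-4-yloxy]diphenylsilane | CCC[C@@H](O[Si](c1ccccc1)(c1ccccc1)C(C)(C)C)CCCC=C | intermediate
5 | (5R)-5-(tert-butyldiphenylsilyloxy)octanal | CCC[C@@H](O[Si](c1ccccc1)(c1ccccc1)C(C)(C)C)CCCC=O | intermediate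
6 | cyclohexanone | O=C1CCCCC1 | starting material
7 | cyclohexanone lithium enolate (not isolated) | [Li]OC1=CCCCC1 | intermediate
8 | 2-[(5R)-5-(tert-butyldiphenylsilyloxy)-1-hydroxyoctyl]cyclohexan-1-one (diastereomer mixture) | CCC[C@@H](O[Si](c1ccccc1)(c1ccccc1)C(C)(C)C)CCCC(O)C1CCCCC1=O | intermediate
9 | methanesulfonate of 8 at C1' (not isolated) | CCC[C@@H](O[Si](c1ccccc1)(c1ccccc1)C(C)(C)C)CCCC(OS(C)(=O)=O)C1CCCCC1=O | intermediate
10 | (2E)-2-[(5R)-5-(tert-butyldiphenylsilyloxy)octylidene]cyclohexan-1-one | CCC[C@@H](O[Si](c1ccccc1)(c1ccccc1)C(C)(C)C)CCC/C=C1\CCCCC1=O | intermediate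
11 | lithium (6E)-6-[(5R)-5-(tert-butyldiphenylsilyloxy)octylidene]cyclohex-1-en-1-olate (not isolated) | CCC[C@@H](O[Si](c1ccccc1)(c1ccccc1)C(C)(C)C)CCC/C=C1\CCCC=C1O[Li] | intermediate
12 | (6E)-6-[(5R)-5-(tert-butyldiphenylsilyloxy)octylidene]cyclohex-1-en-1-yl trifluoromethanesulfonate | CCC[C@@H](O[Si](c1ccccc1)(c1ccccc1)C(C)(C)C)CCC/C=C1\CCCC=C1OS(=O)(=O)C(F)(F)F | intermediate
13 | (S)-but-3-yn-2-ol | C[C@H](O)C#C | starting material
14 | (S)-triethyl(but-3-yn-2-yloxy)silane | C[C@H](O[Si](CC)(CC)CC)C#C | intermediate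
15 | triethyl{[(2S,3E)-4-(4,4,5,5-tetramethyl-1,3,2-dioxaborolan-2-yl)but-3-en-2-yl]oxy}silane | C[C@H](O[Si](CC)(CC)CC)/C=C/B1OC(C)(C)C(C)(C)O1 | intermediate
16 | (6E)-6-[(5R)-5-(tert-butyldiphenylsilyloxy)octylidene]-1-[(1E,3S)-3-(triethylsilyloxy)but-1-en-1-yl]cyclohex-1-ene | C[C@H](O[Si](CC)(CC)CC)/C=C/C1=CCCC\C1=C/CCC[C@H](O[Si](c2ccccc2)(c2ccccc2)C(C)(C)C)CCC | intermediate
17 | tert-butyl N-hydroxycarbamate | CC(C)(C)OC(=O)NO | starting material
18 | tert-butyl nitrosoformate (not isolated) | CC(C)(C)OC(=O)N=O | intermediate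
19 | tert-butyl (3R,8aR,5E)-5-[(5R)-5-(tert-butyldiphenylsilyloxy)octylidene]-3-[(1S)-1-(triethylsilyloxy)ethyl]-3,5,6,7,8,8a-hexahydro-1H-2,1-benzoxazine-1-carboxylate | C[C@H](O[Si](CC)(CC)CC)[C@H]1C=C2/C(=C/CCC[C@H](O[Si](c3ccccc3)(c3ccccc3)C(C)(C)C)CCC)CCC[C@H]2N(C(=O)OC(C)(C)C)O1 | intermediate
20 | tert-butyl (3R,8aR,5E)-5-[(5R)-5-(tert-butyldiphenylsilyloxy)octylidene]-3-[(1S)-1-hydroxyethyl]-3,5,6,7,8,8a-hexahydro-1H-2,1-benzoxazine-1-carboxylate | C[C@H](O)[C@H]1C=C2/C(=C/CCC[C@H](O[Si](c3ccccc3)(c3ccccc3)C(C)(C)C)CCC)CCC[C@H]2N(C(=O)OC(C)(C)C)O1 | intermediate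
21 | tert-butyl (3R,8aR,5E)-3-acetyl-5-[(5R)-5-(tert-butyldiphenylsilyloxy)octylidene]-3,5,6,7,8,8a-hexahydro-1H-2,1-benzoxazine-1-carboxylate | CC(=O)[C@H]1C=C2/C(=C/CCC[C@H](O[Si](c3ccccc3)(c3ccccc3)C(C)(C)C)CCC)CCC[C@H]2N(C(=O)OC(C)(C)C)O1 | intermediate
22 | tert-butyl N-[(1R,2Z,3E)-3-[(5R)-5-(tert-butyldiphenylsilyloxy)octylidene]-2-[(2R)-2-hydroxy-3-oxobutylidene]cyclohexyl]carbamate | CC(=O)[C@H](O)/C=C1/C(=C/CCC[C@H](O[Si](c2ccccc2)(c2ccccc2)C(C)(C)C)CCC)CCC[C@H]1NC(=O)OC(C)(C)C | intermediate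
23 | (3R)-4-[(1Z,2E,6R)-6-amino-2-[(5R)-5-(tert-butyldiphenylsilyloxy)octylidene]cyclohexylidene]-3-hydroxybutan-2-one (trifluoroacetate salt in the flask, not isolated) | CC(=O)[C@H](O)/C=C1/C(=C/CCC[C@H](O[Si](c2ccccc2)(c2ccccc2)C(C)(C)C)CCC)CCC[C@H]1N | intermediate
24 | (3R,8aR,5E)-5-[(5R)-5-(tert-butyldiphenylsilyloxy)octylidene]-2-methyl-3,5,6,7,8,8a-hexahydroquinolin-3-ol (cyclic imine, not isolated) | O[C@@H]1C=C2/C(=C/CCC[C@H](O[Si](c3ccccc3)(c3ccccc3)C(C)(C)C)CCC)CCC[C@H]2N=C1C | intermediate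
25 | (2S,3R,8aR,5E)-5-[(5R)-5-(tert-butyldiphenylsilyloxy)octylidene]-2-methyl-1,2,3,5,6,7,8,8a-octahydroquinolin-3-ol | O[C@@H]1C=C2/C(=C/CCC[C@H](O[Si](c3ccccc3)(c3ccccc3)C(C)(C)C)CCC)CCC[C@H]2N[C@H]1C | intermediate
26 | tert-butyl (2S,3R,8aR,5E)-5-[(5R)-5-(tert-butyldiphenylsilyloxy)octylidene]-3-hydroxy-2-methyl-3,5,6,7,8,8a-hexahydroquinoline-1(2H)-carboxylate | O[C@@H]1C=C2/C(=C/CCC[C@H](O[Si](c3ccccc3)(c3ccccc3)C(C)(C)C)CCC)CCC[C@H]2N(C(=O)OC(C)(C)C)[C@H]1C | intermediate
27 | tert-butyl (2S,3R,4aS,5S,8aR)-5-[(5R)-5-(tert-butyldiphenylsilyloxy)octyl]-3-hydroxy-2-methyloctahydroquinoline-1(2H)-carboxylate | O[C@@H]1C[C@H]2[C@@H](CCCC[C@H](O[Si](c3ccccc3)(c3ccccc3)C(C)(C)C)CCC)CCC[C@H]2N(C(=O)OC(C)(C)C)[C@H]1C | intermediate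
28 | (2E,4E)-octa-2,4-dienoic acid | CCC/C=C/C=C/C(=O)O | starting material
29 | (2E,4E)-octa-2,4-dienoic 2,4,6-trichlorobenzoic anhydride (not isolated) | CCC/C=C/C=C/C(=O)OC(=O)c1c(Cl)cc(Cl)cc1Cl | intermediate
30 | tert-butyl (2S,3R,4aS,5S,8aR)-5-[(5R)-5-(tert-butyldiphenylsilyloxy)octyl]-2-methyl-3-[(2E,4E)-octa-2,4-dienoyloxy]octahydroquinoline-1(2H)-carboxylate | CCC/C=C/C=C/C(=O)O[C@@H]1C[C@H]2[C@@H](CCCC[C@H](O[Si](c3ccccc3)(c3ccccc3)C(C)(C)C)CCC)CCC[C@H]2N(C(=O)OC(C)(C)C)[C@H]1C | intermediate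
31 | tert-butyl (2S,3R,4aS,5S,8aR)-5-[(5R)-5-hydroxyoctyl]-2-methyl-3-[(2E,4E)-octa-2,4-dienoyloxy]octahydroquinoline-1(2H)-carboxylate | CCC/C=C/C=C/C(=O)O[C@@H]1C[C@H]2[C@@H](CCCC[C@H](O)CCC)CCC[C@H]2N(C(=O)OC(C)(C)C)[C@H]1C | intermediate
32 | lepadin H, (2S,3R,4aS,5S,8aR)-5-[(5R)-5-hydroxyoctyl]-2-methyldecahydroquinolin-3-yl (2E,4E)-octa-2,4-dienoate | CCC/C=C/C=C/C(=O)O[C@@H]1C[C@H]2[C@@H](CCCC[C@H](O)CCC)CCC[C@H]2N[C@H]1C | target

Total steps: 19. Longest linear sequence: 17 (steps 1–6, then 9–19); steps 7 and 8 form the short branch.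

Steps most likely to fail

Step 10. The C2 centre may discriminate the two diene faces only weakly, and the very reactive acylnitroso species may add a second time to the s-cis diene formed in 19 or attack C5=C1' in an ene reaction. The fallback sets out from 16 and returns at 20. The acylnitroso partner is replaced by a much slower α-chloronitroso dienophile, the known reagent 1-chloro-1-nitrosocyclohexane, in CHCl3–MeOH at −20 °C. Its later, tighter transition state and bulky N-substituent should raise substrate-controlled facial and regiochemical discrimination, and it should neither undergo ene reactions nor add to the deactivated diene of the adduct. The same N–C8a and O–C3 bonds form, giving the N-(1-chlorocyclohexyl) cycloadduct F1, which methanol solvolyses as it forms. The hydrogen chloride released also removes the triethylsilyl ether, so that the N-unsubstituted hydroxy oxazine F2 is obtained as its hydrochloride. Boc2O with NaHCO3 in THF–water then acylates nitrogen and gives 20.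

Step 14. The unprotected cyclic imine is a 3-hydroxy-dihydropyridine that may lose water to a pyridine, shift to the amino ketone (Amadori-type) or suffer acid-promoted migration of the diene before hydride arrives, and the reduction may lose facial control. The fallback sets out from 22 and returns at 26, keeping nitrogen acylated throughout. The ring-chain tautomer of 22, the cyclic N-Boc hemiaminal F3, is ionised with BF3·OEt2 in CH2Cl2 at −78 °C in the presence of Et3SiH. The resulting N-acyliminium ion F4 should take hydride along the axial trajectory anti to the C8a–C8 bond, giving the 2,6-cis product. This is 26 directly, so steps 14 and 15 are both bypassed.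

Step 16. The chelating s-cis diene may inhibit the iridium catalyst, and hydrogen may add to the remote exocyclic C5=C1' bond incompletely or without facial control, since the C3 hydroxyl is three bonds further from it. The fallback sets out from 26 and returns at 27. The locked s-cis diene is first reduced by 1,4-addition of hydrogen with (η6-naphthalene)Cr(CO)3 under H2 (70 bar) in acetone at 25 °C, a reaction specific to s-cis 1,3-dienes, which moves the unsaturation into the single tetrasubstituted C4a=C5 alkene F5. Hydroxyl-directed hydrogenation of F5 with [Ir(cod)(PCy3)(py)]PF6 at raised pressure then delivers both hydrogens in one syn addition from the O3 face, so H4a and H5 are necessarily cis to each other and to O3, giving 27.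

Further compounds
F1 | step 10 | tert-butyl-free N-(1-chlorocyclohexyl) cycloadduct, (3R,8aR,5E)-5-[(5R)-5-(tert-butyldiphenylsilyloxy)octylidene]-1-(1-chlorocyclohexyl)-3-[(1S)-1-(triethylsilyloxy)ethyl]-3,5,6,7,8,8a-hexahydro-1H-2,1-benzoxazine | C[C@H](O[Si](CC)(CC)CC)[C@H]1C=C2/C(=C/CCC[C@H](O[Si](c3ccccc3)(c3ccccc3)C(C)(C)C)CCC)CCC[C@H]2N(C4(Cl)CCCCC4)O1
F2 | step 10 | N-unsubstituted hydroxy oxazine, (1S)-1-[(3R,8aR,5E)-5-[(5R)-5-(tert-butyldiphenylsilyloxy)octylidene]-3,5,6,7,8,8a-hexahydro-1H-2,1-benzoxazin-3-yl]ethan-1-ol | C[C@H](O)[C@H]1C=C2/C(=C/CCC[C@H](O[Si](c3ccccc3)(c3ccccc3)C(C)(C)C)CCC)CCC[C@H]2NO1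
F3 | step 14 | cyclic N-Boc hemiaminal, tert-butyl (3R,8aR,5E)-5-[(5R)-5-(tert-butyldiphenylsilyloxy)octylidene]-2,3-dihydroxy-2-methyl-3,5,6,7,8,8a-hexahydroquinoline-1(2H)-carboxylate (C2 epimers) | O[C@@H]1C=C2/C(=C/CCC[C@H](O[Si](c3ccccc3)(c3ccccc3)C(C)(C)C)CCC)CCC[C@H]2N(C(=O)OC(C)(C)C)C1(C)O
F4 | step 14 | N-acyliminium ion, (3R,8aR,5E)-1-(tert-butoxycarbonyl)-5-[(5R)-5-(tert-butyldiphenylsilyloxy)octylidene]-3-hydroxy-2-methyl-3,5,6,7,8,8a-hexahydroquinolin-1-ium | O[C@@H]1C=C2/C(=C/CCC[C@H](O[Si](c3ccccc3)(c3ccccc3)C(C)(C)C)CCC)CCC[C@H]2[N+](C(=O)OC(C)(C)C)=C1C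
F5 | step 16 | tetrasubstituted alkene, tert-butyl (2S,3R,8aR)-5-[(5R)-5-(tert-butyldiphenylsilyloxy)octyl]-3-hydroxy-2-methyl-3,4,6,7,8,8a-hexahydroquinoline-1(2H)-carboxylate | O[C@@H]1CC2=C(CCCC[C@H](O[Si](c3ccccc3)(c3ccccc3)C(C)(C)C)CCC)CCC[C@H]2N(C(=O)OC(C)(C)C)[C@H]1C
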